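**Retrosynthetic overview** (ring numbering: O1–O2–C3(CH3, CH2CO2H)–C4H2–C5(CH3, 10-phenyldecyl))
1. Andavadoic acid comes from its methyl ester; saponification is the last step.
2. The only ring, the 1,2-dioxolane, is cut at C3–C4 and O1–C5. This gives methyl 3-methoxy-3-(triethylsilylperoxy)butanoate (peroxycarbenium precursor, supplies C3/O2/O1) and 2-methyl-12-phenyldodec-1-ene (supplies C4/C5). They are joined in one convergent, catalytic asymmetric formal [3+2] annulation that also sets both fully substituted stereocentres.
3. Enabling feature: C3 carries O2, so it is a masked ketone carbon (acetoacetate level) that can become a C=O(+)–O cation. C5 is a fully alkylated carbon on O1, so it is a latent tertiary cation. The unsubstituted C4H2 between them is the CH2 end of an isopropenyl alkene. The ester carbonyl of the C3 arm lies 1,3 to O1 and can take over the silyl group.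
4. Peroxide half: ozonolysis of methyl 3-methylbut-3-enoate in methanol, then O-silylation. Alkene half: 10-bromodec-1-ene by hydroboration/Suzuki coupling with iodobenzene, then copper-catalysed isopropenylation.

Key step: step 5

Assumption: methyl 3-methylbut-3-enoate, 10-bromodec-1-ene and both antipodes of a BINOL-derived imidodiphosphorimidate (IDPi) acid are taken as purchasable; the catalyst is not counted as a step.

Step 1
Reactants: 1 10-bromodec-1-ene; 2 9-borabicyclo[3.3.1]nonane (9-BBN-H); 3 iodobenzene
Product: 5 (10-bromodecyl)benzene, via B-alkyl-9-BBN 4 (not isolated)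
Conditions: 9-BBN-H, THF, 0 °C to rt; then PhI, PdCl2(dppf) (cat.), AsPh3 (cat.), Cs2CO3, DMF–THF–H2O, rt
Reagents that add atoms: none
Why: Anti-Markovnikov hydroboration of the terminal alkene followed by B-alkyl Suzuki–Miyaura coupling joins the sp3 chain to the arene, the unactivated primary C–Br bond being inert to Pd(dppf) at room temperature; no stereocentre is formed.

Step 2
Reactants: 5 (10-bromodecyl)benzene; 6 isopropenylmagnesium bromide
Product: 7 2-methyl-12-phenyldodec-1-ene
Conditions: Li2CuCl4 (cat.), THF–NMP, 0 °C to rt
Reagents that add atoms: none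
Why: Copper-catalysed (Kochi-type) cross-coupling of an alkenyl Grignard reagent with a primary alkyl bromide installs the 1,1-disubstituted alkene as a single positional isomer; no stereocentre is formed.

Step 3
Reactants: 8 methyl 3-methylbut-3-enoate
Product: 11 methyl 3-hydroperoxy-3-methoxybutanoate (racemic), via primary ozonide 9 (not isolated), via carbonyl oxide 10 (not isolated)
Conditions: O3, CH2Cl2–MeOH, −78 °C; N2 purge; concentration below 20 °C, no reductant
Reagents that add atoms: ozone [O-][O+]=O; methanol CO
Why: Ozonolysis in methanol (Criegee mechanism) cleaves the primary ozonide of a 1,1-disubstituted alkene to formaldehyde and the more substituted ketone O-oxide, which methanol traps as the α-methoxy hydroperoxide; the new stereocentre is racemic and is erased again in step 5.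

Step 4
Reactants: 11 methyl 3-hydroperoxy-3-methoxybutanoate
Product: 12 methyl 3-methoxy-3-[(triethylsilyl)peroxy]butanoate (racemic)
Conditions: Et3SiCl, imidazole, CH2Cl2, 0 °C
Reagents that add atoms: chlorotriethylsilane CC[Si](Cl)(CC)CC
Why: O-silylation of the acidic hydroperoxide with a chlorosilane and imidazole should outrun any reaction at the ester at 0 °C and puts on the peroxide oxygen the group that leaves from it in step 5; the stereocentre stays racemic.

Step 5
Reactants: 12 methyl 3-methoxy-3-[(triethylsilyl)peroxy]butanoate; 7 2-methyl-12-phenyldodec-1-ene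
Product: 16 methyl 2-[(3R,5S)-3,5-dimethyl-5-(10-phenyldecyl)-1,2-dioxolan-3-yl]acetate, via peroxycarbenium ion 13 (not isolated), via tertiary carbocation 14 (not isolated), via silyl dioxolanium ion 15 (not isolated)
Conditions: IDPi acid (N-triflyl, bulky 3,3'-aryl groups, 5 mol %, antipode chosen by a test run), slight excess of 12, CH2Cl2–toluene, −78 °C, strictly anhydrous; Et3N quench; chromatography to remove any C5 epimer
Reagents that add atoms: none
Why: Proposed new method: the strong chiral acid, and after the first turnover the Et3Si+ that each ring closure releases (silylium-type asymmetric counteranion-directed catalysis), removes the methoxy group of 12 as Et3SiOMe and leaves peroxycarbenium ion 13 paired with the confined IDPi anion; the CH2 terminus of alkene 7 attacks its carbon (C4–C3 bond), the tertiary cation 14 is captured by the distal silylated peroxide oxygen (O1–C5 bond) to give 15, and loss of Et3Si+ gives 16. The closest known reaction types are the formal [3+2] annulation of triethylsilylperoxy ketals with 1,1-disubstituted alkenes under stoichiometric SnCl4 or TiCl4, which gives racemic tetrasubstituted 1,2-dioxolanes, and IDPi/silylium catalysis of additions to oxocarbenium ions and of ether-forming closures on tertiary cationic carbons; only the pairing of a peroxycarbenium ion with a chiral anion is new. The 1,2-dioxolane closes stepwise, and the ring-closing event is the collapse of an oxygen lone pair on an open tertiary cation, formally 5-endo with respect to the former C4=C5 π bond, which is unproblematic because no π bond has to be approached at a fixed angle. C3 is set in the C–C bond formation by the chiral anion, which covers one face of 13 and can tell the methyl group from the Lewis-basic CH2CO2Me arm; which antipode of the catalyst gives 3R has to be found in a test run. C5 is set in the ring closure by relay from C3: since the anion is not nucleophilic, the best acceptor for the leaving Et3Si group is the ester carbonyl of the C3 arm (seven-membered shuttle), so productive closure holds the silyl group on O1 on the face of that arm, the smaller C5 methyl group takes the place beside it and the 10-phenyldecyl chain the opposite face, which is the arm/chain trans relation of the target and should be reinforced by the chiral pocket. The step also needs Markovnikov regioselectivity (secured by the 1,1-disubstitution of 7, which lets only the CH2 end attack and only a tertiary cation form), ionisation of C–OMe instead of C–OOSi (secured by the more basic methoxy oxygen), attack by the alkene instead of the far less nucleophilic monoalkylbenzene ring, and closure faster than proton loss from 14 (secured by the nearby O1 and the very weakly basic anion).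

Step 6
Reactants: 16 methyl 2-[(3R,5S)-3,5-dimethyl-5-(10-phenyldecyl)-1,2-dioxolan-3-yl]acetate
Product: 18 andavadoic acid, via lithium carboxylate 17 (not isolated)
Conditions: LiOH·H2O, THF–H2O, 0 °C to rt; then 1 M HCl to pH 3
Reagents that add atoms: lithium hydroxide [Li+].[OH-]
Why: Saponification (BAc2) of an unhindered methyl ester; the dioxolane has no hydrogen on its oxygen-bearing carbons, so Kornblum–DeLaMare cleavage is impossible, and the carboxylate once formed resists enolisation, so C3 and C5 should stay untouched.

**Compound list**
1 | 10-bromodec-1-ene | C=CCCCCCCCCBr | starting material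
2 | 9-borabicyclo[3.3.1]nonane (9-BBN-H) | B1C2CCCC1CCC2 | starting material
3 | iodobenzene | Ic1ccccc1 | starting material
4 | 9-(10-bromodecyl)-9-borabicyclo[3.3.1]nonane | BrCCCCCCCCCCB1C2CCCC1CCC2 | intermediate
5 | (10-bromodecyl)benzene | BrCCCCCCCCCCc1ccccc1 | intermediate
6 | isopropenylmagnesium bromide | CC(=C)[Mg]Br | starting material
7 | 2-methyl-12-phenyldodec-1-ene | C=C(C)CCCCCCCCCCc1ccccc1 | intermediate
8 | methyl 3-methylbut-3-enoate | C=C(C)CC(=O)OC | starting material
9 | primary ozonide, methyl 2-(4-methyl-1,2,3-trioxolan-4-yl)acetate | COC(=O)CC1(C)COOO1 | intermediate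
10 | carbonyl oxide of methyl acetoacetate | COC(=O)CC(C)=[O+][O-] | intermediate
11 | methyl 3-hydroperoxy-3-methoxybutanoate (racemic) | COC(=O)CC(C)(OC)OO | intermediate
12 | methyl 3-methoxy-3-[(triethylsilyl)peroxy]butanoate (racemic) | COC(=O)CC(C)(OC)OO[Si](CC)(CC)CC | intermediate
13 | peroxycarbenium ion, (4-methoxy-4-oxobutan-2-ylidene)(triethylsilyloxy)oxonium, IDPi anion as counterion | COC(=O)CC(C)=[O+]O[Si](CC)(CC)CC | intermediate
14 | C5 carbenium ion of methyl (3R)-3,5-dimethyl-15-phenyl-3-[(triethylsilyl)peroxy]pentadecanoate, IDPi anion as counterion | C[C+](CCCCCCCCCCc1ccccc1)C[C@](C)(CC(=O)OC)OO[Si](CC)(CC)CC | intermediate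
15 | (3R,5S)-3-(2-methoxy-2-oxoethyl)-3,5-dimethyl-5-(10-phenyldecyl)-1-(triethylsilyl)-1,2-dioxolan-1-ium, IDPi anion as counterion | C[C@]1(CCCCCCCCCCc2ccccc2)C[C@](C)(CC(=O)OC)O[O+]1[Si](CC)(CC)CC | intermediate
16 | methyl 2-[(3R,5S)-3,5-dimethyl-5-(10-phenyldecyl)-1,2-dioxolan-3-yl]acetate (the two methyl groups trans; ester arm and chain trans) | C[C@]1(CCCCCCCCCCc2ccccc2)C[C@](C)(CC(=O)OC)OO1 | intermediate
17 | lithium 2-[(3R,5S)-3,5-dimethyl-5-(10-phenyldecyl)-1,2-dioxolan-3-yl]acetate | C[C@]1(CCCCCCCCCCc2ccccc2)C[C@](C)(CC(=O)[O-])OO1.[Li+] | intermediate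
18 | andavadoic acid, 2-[(3R,5S)-3,5-dimethyl-5-(10-phenyldecyl)-1,2-dioxolan-3-yl]acetic acid | C[C@]1(CCCCCCCCCCc2ccccc2)C[C@](C)(CC(=O)O)OO1 | target

**Total step count:** 6. **Longest linear sequence:** 4 steps (8 → 11 → 12 → 16 → 18, and equally 1 → 5 → 7 → 16 → 18).

**Steps most likely to fail**

1. **Step 5 (Proposed new method).** Several things may go wrong:
   - Facial discrimination at the peroxycarbenium carbon or at the tertiary cation may be too low.
   - The cation may lose a proton (ene-type outcome).
   - The strong Lewis acid may trigger O–O heterolysis of the silyl peroxide with 1,2-migration.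

   The fallback uses known chemistry, sets out from 12 and 7 and comes back at 18. Stoichiometric SnCl4 in CH2Cl2 at −78 °C (the known racemic annulation) should give both diastereomers as racemates. Chromatography isolates the racemic methyl ester with arm and chain trans F1. LiOH in THF–H2O gives the racemic acid F2. Activation with pivaloyl chloride/Et3N and N-acylation of lithiated (S)-4-benzyloxazolidin-2-one gives two diastereomeric imides, which are separated on silica gel or by crystallisation. The wanted one is the (3R,5S,4'S)-imide F3, whose configuration is to be secured by crystal structure analysis. LiOH/H2O2 at 0 °C then releases 18.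

2. **Step 4.** Before silylation is complete, the free hydroperoxide may attack its own ester carbonyl (five-membered peroxylactonisation) or lose methanol. The low-molecular-weight peroxide also limits the scale.

   The fallback sets out from alkene 7 and comes back at 18. It carries the C3 arm at the alcohol oxidation level, so that no ester lies within reach of the OOH group.
   - Purchased 3-methylbut-3-en-1-yl acetate F4 is ozonised in CH2Cl2–MeOH to 3-hydroperoxy-3-methoxybutyl acetate F5.
   - Silylation (Et3SiCl, imidazole) gives 3-methoxy-3-[(triethylsilyl)peroxy]butyl acetate F6.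
   - Annulation with 7 as in step 5 gives 2-[(3S,5S)-3,5-dimethyl-5-(10-phenyldecyl)-1,2-dioxolan-3-yl]ethyl acetate F7. The spatial arrangement is the same; the C3 descriptor changes only by priority.
   - K2CO3 in MeOH gives the primary alcohol F8.
   - TEMPO (cat.)/PhI(OAc)2 in MeCN–H2O oxidises it to 18.

3. **Step 6.** The β-peroxy ester may enolise and open by retro-oxa-Michael reaction. Re-closure would then scramble C3.

   The fallback sets out from 16 and comes back at 18 without any basic medium. DIBAL-H (one equivalent, CH2Cl2, −78 °C) gives the aldehyde F9. Pinnick oxidation (NaClO2, NaH2PO4, 2-methylbut-2-ene, t-BuOH–H2O) then gives 18.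

**Further compounds**
F1 | step 5 | racemic methyl 2-[(3R*,5S*)-3,5-dimethyl-5-(10-phenyldecyl)-1,2-dioxolan-3-yl]acetate | C[C@]1(CCCCCCCCCCc2ccccc2)C[C@](C)(CC(=O)OC)OO1.C[C@@]1(CCCCCCCCCCc2ccccc2)C[C@@](C)(CC(=O)OC)OO1
F2 | step 5 | racemic 2-[(3R*,5S*)-3,5-dimethyl-5-(10-phenyldecyl)-1,2-dioxolan-3-yl]acetic acid | C[C@]1(CCCCCCCCCCc2ccccc2)C[C@](C)(CC(=O)O)OO1.C[C@@]1(CCCCCCCCCCc2ccccc2)C[C@@](C)(CC(=O)O)OO1
F3 | step 5 | (4S)-4-benzyl-3-{2-[(3R,5S)-3,5-dimethyl-5-(10-phenyldecyl)-1,2-dioxolan-3-yl]acetyl}oxazolidin-2-one | C[C@]1(CCCCCCCCCCc2ccccc2)C[C@](C)(CC(=O)N2[C@@H](Cc3ccccc3)COC2=O)OO1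
F4 | step 4 | 3-methylbut-3-en-1-yl acetate (purchased) | C=C(C)CCOC(C)=O
F5 | step 4 | 3-hydroperoxy-3-methoxybutyl acetate (racemic) | CC(=O)OCCC(C)(OC)OO
F6 | step 4 | 3-methoxy-3-[(triethylsilyl)peroxy]butyl acetate (racemic) | CC(=O)OCCC(C)(OC)OO[Si](CC)(CC)CC
F7 | step 4 | 2-[(3S,5S)-3,5-dimethyl-5-(10-phenyldecyl)-1,2-dioxolan-3-yl]ethyl acetate | C[C@]1(CCCCCCCCCCc2ccccc2)C[C@](C)(CCOC(C)=O)OO1
F8 | step 4 | 2-[(3S,5S)-3,5-dimethyl-5-(10-phenyldecyl)-1,2-dioxolan-3-yl]ethanol | C[C@]1(CCCCCCCCCCc2ccccc2)C[C@](C)(CCO)OO1
F9 | step 6 | 2-[(3R,5S)-3,5-dimethyl-5-(10-phenyldecyl)-1,2-dioxolan-3-yl]acetaldehyde | C[C@]1(CCCCCCCCCCc2ccccc2)C[C@](C)(CC=O)OO1
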